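## Analysis of the target

The target 25 is a depsidone. Ring A and ring B are joined by a diaryl ether oxygen (a5–O–b1) and by an ester (a4–C(=O)–O–b2), which together close the central seven-membered dioxepinone. Ring B also carries a fused hydroxyphthalide: the lactone carbonyl sits on b5 and the lactol carbon on b6. Ring B is fully substituted, ring A has one hydrogen (a2), and the ether oxygen is flanked by four ortho substituents (a4, a6, b2, b6). The only stereocentre is the lactol carbon, (R). It is a hemiacylal that can open to the achiral 2-formylbenzoic acid form, so it has no partner to be relayed from and must be set late and kept away from base and water. The sensitive groups are the aryl ester of the seven-membered lactone (base), the a6 hydroxymethyl group (a benzylic alcohol between two ring oxygens, prone to ionisation in acid and to hydrogenolysis), the b4 phenol and the lactol. The plan rests on one feature of ring B: the b4 hydroxyl is para to the ether oxygen on b1, and the ester oxygen sits on b2 next to b1. Ring B is therefore a hydroquinone mono-aryl ether with one extra oxygen, and that oxygen can come from the ring A carboxyl group (a4) if the b4 phenol is oxidised, the carboxyl adds at the para carbon b1 and then moves to b2. The ether made beforehand then has only three ortho substituents, and ring B needs only two oxygens.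

## Retrosynthetic reasoning

**25 from 24.** The last operation removes two acetyl groups, one from the a6 oxygen and one from the lactol oxygen. The stereocentre is carried as an acylal, which cannot ring-open. The cleavage must break the acyl–oxygen bonds and not the C–O bond at the stereocentre, and it must avoid water and base; an enzymatic transesterification does this.

**24 from 23.** The stereocentre is set by enantioselective acetylation of the racemic lactol 23 while its two enantiomers interconvert through the ring-opened form (dynamic kinetic resolution). The a6 oxygen is already acetylated and the b4 phenol is chelated to the phthalide carbonyl, so only the lactol hydroxyl reacts.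

**23 from 21 (via 22).** The lactol is cut back to a b6 formyl group and a b5 methyl ester. The forward step uses the formyl group as a neighbouring group: its hydrate attacks the adjacent ester, which makes this one ester far more labile than the a6 acetate or the aryl lactone in 21.

**21 from 19 (via 20), the key disconnection.** The bond between the carboxyl oxygen and b2 is cut, which opens the seven-membered lactone and removes the b2 oxygen from ring B altogether. What is gained is a precursor, 19, whose ring B is a plain hydroquinone derivative and whose ether is one ortho substituent less crowded. The forward reaction has to oxidise the b4 phenol, attach the carboxyl oxygen at b1 (spiro ketal 20), and move it to b2 with rearomatisation.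

**19 from 17 (via 18).** The carboxylic acid, the b4 phenol and the b6 aldehyde of 19 are masked in 17 as a 2-(trimethylsilyl)ethyl ester, a silyl ether and a diethyl acetal. One fluoride treatment frees the first two and dilute acid then frees the third. The order matters: a free formyl group next to the b5 ester would make that ester base-labile, so it is released only after the basic step. A benzyl ester for ring A is excluded, because the a6 acetoxymethyl group is itself a benzylic ester and would be hydrogenolysed.

**17 from 7 and 16.** The ether is cut at the a5–O bond. Ring B contributes the oxygen as the free b1 phenol of 7, and ring A is the electrophile as the aryl triflate 16, whose ortho ester makes it electron-poor. In 7 the aldehyde is an acetal, so the phenol is electron-rich and does not chelate the catalyst. The forward reaction is a palladium-catalysed C–O coupling giving an ether with three ortho substituents.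

**7 from 2 and 5 (via 6).** Ring B is cut at b4–b5 and b1–b6, a Diels–Alder disconnection to the silyloxyfuran 2 and the ynoate 5. The ester directs the cycloaddition, so it ends next to the silyloxy-bearing carbon (b4) and the acetal next to the former furan oxygen, which becomes the free b1 hydroxyl. The two hydroxyls are thus differentiated as they are made, in the sense the coupling needs, and b5 and b6 arrive at the right oxidation levels. The formyl-directed pairing with the isomeric diene would give the same carbon pattern but with the silyl group on b1 and a free aldehyde; it is kept as a fallback.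

**2 from 1 and 5 from 3 (via 4).** The diene is the silyl dienol ether of butenolide 1. The dienophile comes from alkyne 3 by acylation of its acetylide 4.

**16 from 8.** Ring A keeps all its carbons and oxygens from 8. The a5 oxygen becomes the triflate leaving group, the a1 hydroxyl is methylated (9), and the a6 carbon is introduced by ortho-formylation of phenol 11 (via 12), which has one free ortho position, giving 13. The methyl ester is exchanged for the fluoride-labile ester by way of acid 10, because the hindered methyl ester could not later be cleaved beside the b5 ester. The sequence triflation (14), reduction (15), acetylation (16) is ordered so that a phenoxide never sits next to a benzylic leaving group, which would eliminate to a quinone methide.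

## Alternatives that were turned down

**Alternative 1: ring A built last on the ester by a formal [3+3] benzannulation.**
- Disconnection: a6–a1 and a3–a4.
- Forward key step: a titanium Lewis acid condenses the bis(silyl) dienol ether A2, carried on the ring B aryl ester, with the masked 1,3-dielectrophile A3 to give depside A1. The a5 phenol and the b1 bromide of A1 would then be joined by an intramolecular Ullmann etherification.
- For it: the salicylate is built with defined regiochemistry, both ring B oxygens at b1 and b2 come from an ordinary catechol-type piece, and the ether closure is intramolecular. On that last point it is stronger than the chosen route, which relies on an intermolecular coupling.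
- Against it: the aryl ester must survive double enolisation and the Lewis acid, although an aryl β-keto ester readily loses phenoxide. A1 also has hydrogen on b6, so the lactol carbon would have to be put on a deactivated ring B while the a2 position of ring A is the more nucleophilic site. Its two benzyl ethers call for hydrogenolysis next to the doubly oxygen-flanked a6 benzylic C–O bond.
- Comparison: the chosen strategy brings b5 and b6 in at their final oxidation levels in one cycloaddition and needs no late C–H functionalisation and no benzyl groups.

**Alternative 2: ring A and the dioxepinone formed together by a tethered Diels–Alder reaction.**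
- Disconnection: a4–a5 and a2–a3.
- Forward key step: heating precursor A5, a catechol carrying a but-2-ynoate on the b2 oxygen and a dienyl ether on the b1 oxygen, then dehydrogenating with a quinone oxidant, would give the protected depsidone A4.
- For it: two C–C bonds and two rings form in one step, the regiochemistry is fixed by the tether and by matched polarity, and no aryl–oxygen coupling is needed. In convergence of bond formation it is stronger than the chosen route.
- Against it: A5 contains an acid-labile 1-aryloxy-3-methoxydiene attached through an enol ether to the most hindered oxygen of ring B, which is hard to make and to handle. The aryl ester prefers the conformation that turns the alkyne away from the diene, and the cycloaddition has to pass through a seven-membered tether. The benzyl ether on b4 again forces hydrogenolysis.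
- Comparison: the chosen strategy uses a stable precursor made by established reaction types and concentrates the risk in one oxidation with a single selectivity question.

**Alternative 3: the lactol carbon introduced by carboxylate-directed C–H annulation and one-carbon excision.**
- Disconnection: the b6–carbon bond.
- Forward key step: a pentamethylcyclopentadienyl rhodium catalyst with a copper carboxylate oxidant would annulate the enol ester A8 onto depsidone acid A7, directed by the b5 carboxylate, to give isocoumarin A6. Ozonolysis would then excise one carbon and leave the formyl–carboxyl pair.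
- For it: ring B need not carry an aldehyde through the synthesis, only one ortho C–H bond is available to the directing group, and the ether in A7 has three ortho substituents, as in the chosen route. On the late introduction of the sensitive formyl group it is stronger.
- Against it: the b6 C–H bond lies next to the diaryl ether inside a rigid tricycle. A free b5 acid must be unmasked beside the aryl lactone. Enol esters are less dependable than alkynes in this annulation. Ozone must spare the electron-rich ring A. The depsidone core still has to be closed by a separate lactonisation.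
- Comparison: the chosen strategy uses its oxidation to make the ester C–O bond itself and reaches the same oxidation pattern in fewer steps.

Key step: step 13

Remark: the lactol carbon of 25 can epimerise through ring–chain tautomerism in water or with base; it is assumed to hold its configuration in dry, base-free organic solution and in the solid, so it is fixed in step 15 and released last.

## Route

Step 1
Reactants: 1 3-methylfuran-2(5H)-one
Product: 2 2-(tert-butyldimethylsilyloxy)-3-methylfuran
Conditions: TBSOTf, Et3N, CH2Cl2, 0 °C
Reagents that add atoms: tert-butyldimethylsilyl trifluoromethanesulfonate, CC(C)(C)[Si](C)(C)OS(=O)(=O)C(F)(F)F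
Why: O-silylation of the butenolide and loss of a C5 proton give the aromatic 2-silyloxyfuran (soft enolisation); the hindered silyl group keeps the diene isolable.

Step 2
Reactants: 3 3,3-diethoxyprop-1-yne
Product: 5 methyl 4,4-diethoxybut-2-ynoate, via lithium acetylide 4 (not isolated)
Conditions: n-BuLi, THF, −78 °C; then ClCO2Me, −78 → 0 °C
Reagents that add atoms: methyl chloroformate, COC(=O)Cl
Why: Deprotonation of the terminal alkyne and C-acylation of the acetylide with a chloroformate; the acetal is inert to the base.

Step 3
Reactants: 2 2-(tert-butyldimethylsilyloxy)-3-methylfuran; 5 methyl 4,4-diethoxybut-2-ynoate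
Product: 7 methyl 2-(tert-butyldimethylsilyloxy)-6-(diethoxymethyl)-5-hydroxy-3-methylbenzoate, via oxanorbornadiene adduct 6 (not isolated)
Conditions: PhMe, 110 °C, sealed tube; chromatography on Et3N-deactivated SiO2
Reagents that add atoms: none
Why: Diels–Alder reaction of a 2-silyloxyfuran with an ynoate followed by opening of the oxygen bridge to the phenol; the nucleophilic furan C5 bonds to the ynoate β-carbon, so the ester ends next to the silyloxy carbon (b4/b5) and the acetal next to the new hydroxyl (b1/b6). The silyl group should stay on the oxygen it came with, because the bridge C–O bond that breaks is the one at the silyloxy-bearing carbon.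

Step 4
Reactants: 8 methyl orsellinate (methyl 2,4-dihydroxy-6-methylbenzoate)
Product: 9 methyl 2-hydroxy-4-methoxy-6-methylbenzoate
Conditions: MeI (1.1 equiv), K2CO3, acetone, reflux
Reagents that add atoms: iodomethane, CI
Why: Williamson methylation; the 4-hydroxyl is the more acidic and unhindered one, while the 2-hydroxyl is tied up in a hydrogen bond to the ester and should stay free.

Step 5
Reactants: 9 methyl 2-hydroxy-4-methoxy-6-methylbenzoate
Product: 10 2-hydroxy-4-methoxy-6-methylbenzoic acid
Conditions: KOH, EtOH/H2O, reflux; then aq. HCl, 0 °C
Reagents that add atoms: potassium hydroxide, [K+].[OH-]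
Why: Saponification of the hindered salicylate needs hot alkali, under which the phenoxide carboxylate is stable; cold acidification avoids decarboxylation of the free acid.

Step 6
Reactants: 10 2-hydroxy-4-methoxy-6-methylbenzoic acid
Product: 11 2-(trimethylsilyl)ethyl 2-hydroxy-4-methoxy-6-methylbenzoate
Conditions: Me3SiCH2CH2OH, PPh3, DIAD, THF, 0 °C → rt
Reagents that add atoms: 2-(trimethylsilyl)ethanol, C[Si](C)(C)CCO
Why: Mitsunobu esterification, in which the carboxylate attacks the activated primary alcohol, so the hindered carbonyl carbon need not be attacked; with one equivalent the far less acidic chelated phenol should not compete.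

Step 7
Reactants: 11 2-(trimethylsilyl)ethyl 2-hydroxy-4-methoxy-6-methylbenzoate
Product: 13 2-(trimethylsilyl)ethyl 3-formyl-2-hydroxy-4-methoxy-6-methylbenzoate, via hydroxymethyl phenol 12 (not isolated)
Conditions: MgCl2, Et3N, (CH2O)n, MeCN, reflux
Reagents that add atoms: paraformaldehyde (as formaldehyde), C=O
Why: Casnati–Skattebøl ortho-formylation: the magnesium phenoxide delivers formaldehyde to the only free ortho carbon (a6), and the magnesium alkoxide of 12 is oxidised to the aldehyde by hydride transfer to a second formaldehyde.

Step 8
Reactants: 13 2-(trimethylsilyl)ethyl 3-formyl-2-hydroxy-4-methoxy-6-methylbenzoate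
Product: 14 2-(trimethylsilyl)ethyl 3-formyl-4-methoxy-6-methyl-2-(trifluoromethanesulfonyloxy)benzoate
Conditions: Tf2O, pyridine, CH2Cl2, −20 → 0 °C
Reagents that add atoms: trifluoromethanesulfonic anhydride, O=S(=O)(OS(=O)(=O)C(F)(F)F)C(F)(F)F
Why: O-sulfonylation of an acidic phenol flanked by two carbonyl groups; it is done while a6 is still a formyl group, so no phenoxide ever sits beside a benzylic leaving group.

Step 9
Reactants: 14 2-(trimethylsilyl)ethyl 3-formyl-4-methoxy-6-methyl-2-(trifluoromethanesulfonyloxy)benzoate
Product: 15 2-(trimethylsilyl)ethyl 3-(hydroxymethyl)-4-methoxy-6-methyl-2-(trifluoromethanesulfonyloxy)benzoate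
Conditions: NaBH4, THF/MeOH, −20 °C
Reagents that add atoms: none
Why: Chemoselective borohydride reduction of the aldehyde; the aryl triflate and the hindered ester are not reduced at this temperature.

Step 10
Reactants: 15 2-(trimethylsilyl)ethyl 3-(hydroxymethyl)-4-methoxy-6-methyl-2-(trifluoromethanesulfonyloxy)benzoate
Product: 16 2-(trimethylsilyl)ethyl 3-(acetoxymethyl)-4-methoxy-6-methyl-2-(trifluoromethanesulfonyloxy)benzoate
Conditions: Ac2O, pyridine, DMAP (cat.), CH2Cl2, 0 °C
Reagents that add atoms: acetic anhydride, CC(=O)OC(C)=O
Why: Standard acetylation of a primary alcohol; the acetate makes the electron-rich benzylic oxygen non-nucleophilic and a poorer leaving group for the oxidation and acid of step 13.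

Step 11
Reactants: 7 methyl 2-(tert-butyldimethylsilyloxy)-6-(diethoxymethyl)-5-hydroxy-3-methylbenzoate; 16 2-(trimethylsilyl)ethyl 3-(acetoxymethyl)-4-methoxy-6-methyl-2-(trifluoromethanesulfonyloxy)benzoate
Product: 17 2-(trimethylsilyl)ethyl 3-(acetoxymethyl)-2-[4-(tert-butyldimethylsilyloxy)-2-(diethoxymethyl)-3-(methoxycarbonyl)-5-methylphenoxy]-4-methoxy-6-methylbenzoate
Conditions: Pd(OAc)2 (5 mol %), 2-di-tert-butylphosphino-3,4,5,6-tetramethyl-2′,4′,6′-triisopropylbiphenyl (7.5 mol %), K3PO4, PhMe, 100 °C
Reagents that add atoms: none
Why: Palladium-catalysed diaryl ether synthesis (Buchwald–Hartwig type): zerovalent palladium adds to the electron-poor triflate, the phenoxide of 7 replaces triflate on divalent palladium, and the bulky biaryl phosphine forces C–O reductive elimination. The acetal keeps the phenol electron-rich and non-chelating and protects the neighbouring methyl ester from base-assisted cleavage.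

Step 12
Reactants: 17 2-(trimethylsilyl)ethyl 3-(acetoxymethyl)-2-[4-(tert-butyldimethylsilyloxy)-2-(diethoxymethyl)-3-(methoxycarbonyl)-5-methylphenoxy]-4-methoxy-6-methylbenzoate
Product: 19 3-(acetoxymethyl)-2-[2-formyl-4-hydroxy-3-(methoxycarbonyl)-5-methylphenoxy]-4-methoxy-6-methylbenzoic acid, via acetal acid 18 (not isolated)
Conditions: Bu4NF (3 equiv), THF, 0 °C → rt; then 0.1 M aq. HCl, 0 °C
Reagents that add atoms: water, O
Why: Fluoride attacks silicon only: the aryl silyl ether is cleaved and the silylethyl ester fragments to carboxylate, ethene and fluorosilane, so the hindered carbonyl is never attacked and the acetate should survive. The aldehyde is released afterwards by brief dilute acid, because a free formyl group next to the methyl ester would make that ester labile under the basic fluoride conditions.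

Step 13
Reactants: 19 3-(acetoxymethyl)-2-[2-formyl-4-hydroxy-3-(methoxycarbonyl)-5-methylphenoxy]-4-methoxy-6-methylbenzoic acid
Product: 21 depsidone (11-oxo-11H-dibenzo[b,e][1,4]dioxepine) with a1 OMe, a3 CH3, a6 CH2OAc, b3 CH3, b4 OH, b5 CO2Me and b6 CHO, via spiro quinone ketal 20 (not isolated)
Conditions: PhI(OAc)2 (1.1 equiv), CH2Cl2/(CF3)2CHOH 4:1, 0 °C; then CF3CO2H (5 equiv), 0 °C → rt
Reagents that add atoms: none
Why: Proposed new method: ligand exchange of the b4 phenol on trivalent iodine and loss of iodobenzene make ring B electrophilic at the para carbon b1, which is captured by the ring A carboxyl oxygen in a 6-exo spirocyclisation to the mixed acyloxy/aryloxy quinone ketal 20; the closest known reactions are PhI(OAc)2 spirolactonisation of para-substituted phenols and ketal formation from para-alkoxyphenols. CF3CO2H then protonates the dienone carbonyl of 20, the b1–O(acyl) bond lengthens because the remaining aryloxy oxygen stabilises positive charge at b1, and the carboxyl oxygen bonds to b2, the carbon conjugate to the b4 carbonyl; this is the 1,2-acyloxy shift known from acid treatment of para-quinol esters. Because the acyl carbon is held in the spiro ring, a fully formed dioxolanylium bridge would put a cationic carbon at a bridgehead of a bicyclo[3.2.1] frame, so the shift is expected to be asynchronous and ion-pair-like. The second ring is closed as a ring expansion of the six-membered spiro dioxinone to the seven-membered dioxepinone (formally a 7-endo capture at b2), and loss of the b2 proton restores aromatic ring B with its b4 phenol. No stereocentre results, since the spiro centre of 20 is destroyed. The step needs b2 over b6 and acyloxy over aryloxy migration: b2 is the only dienone carbon bearing hydrogen and so the only one from which aromatisation can follow, b6 is quaternary and flanked by formyl and ester, and the aryloxy group is the poorer leaving group and the better cation-stabilising group, so it stays on b1. Ring A has no free phenol and its a6 oxygen is acylated, so the oxidant has one site of attack and no second nucleophile can reach b1.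

Step 14
Reactants: 21 depsidone with b5 CO2Me, b6 CHO and a6 CH2OAc
Product: 23 racemic hydroxyphthalide (lactol) depsidone with a6 CH2OAc, via ring-opened formyl acid 22 (not isolated)
Conditions: NaHCO3, THF/H2O, 20 °C; then 1 M aq. HCl to pH 2, 0 °C
Reagents that add atoms: water, O
Why: Neighbouring-group-assisted ester hydrolysis: the hydrate anion of the b6 formyl group attacks the adjacent b5 ester through a five-membered ring, which should make this ester hydrolyse far faster than the unassisted a6 acetate and the aryl lactone at bicarbonate pH. On acidification the 2-formylbenzoic acid 22 closes to the lactol by ring–chain tautomerism, necessarily as the racemate.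

Step 15
Reactants: 23 racemic hydroxyphthalide depsidone with a6 CH2OAc
Product: 24 (R)-configured lactol acetate with a6 CH2OAc
Conditions: Amano PS lipase (Burkholderia cepacia, immobilised), vinyl acetate, Et3N (0.1 equiv), PhMe, 35 °C
Reagents that add atoms: vinyl acetate, C=COC(C)=O
Why: Lipase-catalysed acetylation with dynamic kinetic resolution, as established for 5-hydroxyfuran-2(5H)-ones: the enzyme acylates one lactol enantiomer while the other racemises through the amine-assisted ring-opened form, and the acylal product can no longer open. The stereocentre is set by the active site of the enzyme; the sense has to be confirmed on this substrate and a lipase delivering the (R)-acetate chosen. The chelated b4 phenol should not be acylated.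

Step 16
Reactants: 24 (R)-configured lactol acetate with a6 CH2OAc
Product: 25 CNP0367167.1, (R)-configured at the lactol carbon
Conditions: Amano PS lipase and Novozym 435 (Candida antarctica lipase B), n-BuOH, t-BuOMe, 25 °C
Reagents that add atoms: none
Why: Enzymatic alcoholysis transfers both acetyl groups to butanol by acyl–oxygen cleavage, so the C–O bond at the stereocentre is not broken; the medium is dry and free of base, which should suppress ring opening of the released lactol. The lipase of step 15 accepts the (R)-acylal by microscopic reversibility.

## Compound list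

1 | 3-methylfuran-2(5H)-one | CC1=CCOC1=O | starting material
2 | 2-(tert-butyldimethylsilyloxy)-3-methylfuran | Cc1ccoc1O[Si](C)(C)C(C)(C)C | intermediate
3 | 3,3-diethoxyprop-1-yne | CCOC(OCC)C#C | starting material
4 | lithium 3,3-diethoxyprop-1-yn-1-ide (not isolated) | CCOC(OCC)C#C[Li] | intermediate
5 | methyl 4,4-diethoxybut-2-ynoate | CCOC(OCC)C#CC(=O)OC | intermediate
6 | methyl 1-(tert-butyldimethylsilyloxy)-3-(diethoxymethyl)-6-methyl-7-oxabicyclo[2.2.1]hepta-2,5-diene-2-carboxylate, racemic (not isolated) | CCOC(OCC)C1=C(C(=O)OC)C2(O[Si](C)(C)C(C)(C)C)OC1C=C2C | intermediate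
7 | methyl 2-(tert-butyldimethylsilyloxy)-6-(diethoxymethyl)-5-hydroxy-3-methylbenzoate | CCOC(OCC)c1c(O)cc(C)c(O[Si](C)(C)C(C)(C)C)c1C(=O)OC | intermediate
8 | methyl orsellinate (methyl 2,4-dihydroxy-6-methylbenzoate) | COC(=O)c1c(C)cc(O)cc1O | starting material
9 | methyl 2-hydroxy-4-methoxy-6-methylbenzoate | COC(=O)c1c(C)cc(OC)cc1O | intermediate
10 | 2-hydroxy-4-methoxy-6-methylbenzoic acid | Cc1cc(OC)cc(O)c1C(=O)O | intermediate
11 | 2-(trimethylsilyl)ethyl 2-hydroxy-4-methoxy-6-methylbenzoate | Cc1cc(OC)cc(O)c1C(=O)OCC[Si](C)(C)C | intermediate
12 | 2-(trimethylsilyl)ethyl 2-hydroxy-3-(hydroxymethyl)-4-methoxy-6-methylbenzoate, present as its magnesium alkoxide (not isolated) | Cc1cc(OC)c(CO)c(O)c1C(=O)OCC[Si](C)(C)C | intermediate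
13 | 2-(trimethylsilyl)ethyl 3-formyl-2-hydroxy-4-methoxy-6-methylbenzoate | Cc1cc(OC)c(C=O)c(O)c1C(=O)OCC[Si](C)(C)C | intermediate
14 | 2-(trimethylsilyl)ethyl 3-formyl-4-methoxy-6-methyl-2-(trifluoromethanesulfonyloxy)benzoate | Cc1cc(OC)c(C=O)c(OS(=O)(=O)C(F)(F)F)c1C(=O)OCC[Si](C)(C)C | intermediate
15 | 2-(trimethylsilyl)ethyl 3-(hydroxymethyl)-4-methoxy-6-methyl-2-(trifluoromethanesulfonyloxy)benzoate | Cc1cc(OC)c(CO)c(OS(=O)(=O)C(F)(F)F)c1C(=O)OCC[Si](C)(C)C | intermediate
16 | 2-(trimethylsilyl)ethyl 3-(acetoxymethyl)-4-methoxy-6-methyl-2-(trifluoromethanesulfonyloxy)benzoate | Cc1cc(OC)c(COC(C)=O)c(OS(=O)(=O)C(F)(F)F)c1C(=O)OCC[Si](C)(C)C | intermediate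
17 | 2-(trimethylsilyl)ethyl 3-(acetoxymethyl)-2-[4-(tert-butyldimethylsilyloxy)-2-(diethoxymethyl)-3-(methoxycarbonyl)-5-methylphenoxy]-4-methoxy-6-methylbenzoate | COc1cc(C)c(C(=O)OCC[Si](C)(C)C)c(Oc2cc(C)c(O[Si](C)(C)C(C)(C)C)c(C(=O)OC)c2C(OCC)OCC)c1COC(C)=O | intermediate
18 | 3-(acetoxymethyl)-2-[2-(diethoxymethyl)-4-hydroxy-3-(methoxycarbonyl)-5-methylphenoxy]-4-methoxy-6-methylbenzoic acid, present as its tetrabutylammonium salt (not isolated) | COc1cc(C)c(C(=O)O)c(Oc2cc(C)c(O)c(C(=O)OC)c2C(OCC)OCC)c1COC(C)=O | intermediate
19 | 3-(acetoxymethyl)-2-[2-formyl-4-hydroxy-3-(methoxycarbonyl)-5-methylphenoxy]-4-methoxy-6-methylbenzoic acid (precursor of the key step) | COc1cc(C)c(C(=O)O)c(Oc2cc(C)c(O)c(C(=O)OC)c2C=O)c1COC(C)=O | intermediate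
20 | spiro quinone ketal, racemic: b1 carries the ring A aryloxy oxygen and the ring A carboxyl oxygen in a six-membered 1,3-benzodioxin-4-one, ring B is a cyclohexa-2,5-dienone with its carbonyl at b4 (not isolated) | COc1cc(C)c2C(=O)OC3(Oc2c1COC(C)=O)C=C(C)C(=O)C(C(=O)OC)=C3C=O | intermediate
21 | depsidone with a1 OMe, a3 CH3, a6 CH2OAc, b3 CH3, b4 OH, b5 CO2Me, b6 CHO (product of the key step) | COc1cc(C)c2c(c1COC(C)=O)Oc1c(c(C)c(O)c(C(=O)OC)c1C=O)OC2=O | intermediate
22 | the same depsidone with b5 CO2H and b6 CHO, present as its sodium salt (not isolated) | COc1cc(C)c2c(c1COC(C)=O)Oc1c(c(C)c(O)c(C(=O)O)c1C=O)OC2=O | intermediate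
23 | racemic hydroxyphthalide (lactol) depsidone with a6 CH2OAc | COc1cc(C)c2c(c1COC(C)=O)Oc1c(c(C)c(O)c3c1C(O)OC3=O)OC2=O | intermediate
24 | (R)-lactol acetate of the depsidone with a6 CH2OAc | COc1cc(C)c2c(c1COC(C)=O)Oc1c(c(C)c(O)c3c1[C@H](OC(C)=O)OC3=O)OC2=O | intermediate
25 | CNP0367167.1, depsidone with a6 CH2OH, b4 OH and (R)-configured hydroxyphthalide | COc1cc(C)c2c(c1CO)Oc1c(c(C)c(O)c3c1[C@H](O)OC3=O)OC2=O | target

## Step count and least certain steps

Total step count: 16. Longest linear sequence: 13 steps (steps 4 to 16, from 8).

**Step 13 (key step).** Four things may go wrong. The electron-poor, hydrogen-bonded b4 phenol may be oxidised only slowly. Traces of water may hydrolyse the spiro ketal to a quinone with loss of ring A. The aryloxy bond at b1 may ionise instead of the acyloxy bond, or the ketal may not move on at all. The acid may ionise the a6 benzylic acetate.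
Fallback, with known reactions only, from 17 back to 21: HF·pyridine in THF and a dilute aqueous acid work-up should remove the aryl silyl ether and the acetal but keep the silylethyl ester, giving phenol F1. PhI(OAc)2 (or Pb(OAc)4) in acetic acid acetoxylates the para carbon to the para-quinol acetate F2. BF3·OEt2 in CH2Cl2 then brings about the known 1,2-acetoxy shift of quinol acetates to the b2 acetate F3. Anhydrous fluoride (tris(dimethylamino)sulfonium difluorotrimethylsilicate, DMF) removes the silylethyl ester and the phenolic acetate to give hydroxy acid F4. F4 is closed to 21 by carbodiimide lactonisation (DCC, CH2Cl2), the classical depsidone closure; only the b2 hydroxyl can reach the carboxyl group.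

**Step 3.** The ynoate has a single activating group, so the cycloaddition may be slower than thermal decomposition of the silyloxyfuran; the silyl group may migrate to the less hindered b1 oxygen; the ortho-hydroxy acetal may lose ethanol on heating or on silica.
Fallback from 5 back to 7, using formyl instead of ester direction: formic acid converts 5 into methyl 4-oxobut-2-ynoate F5, a far stronger dienophile. It is combined at 0 °C with 2-(triethylsilyloxy)-4-methylfuran F6 (from commercial 4-methylfuran-2(5H)-one, Et3SiOTf, Et3N) to give phenol F7, which has the same carbon pattern but carries the silyl ether on b1 and the free hydroxyl on b4. Silylation of b4 (TBSOTf, 2,6-lutidine) gives bis-silyl ether F8. Aqueous acetic acid in THF removes the labile triethylsilyl group next to the formyl group to give hydroxy aldehyde F9. Triethyl orthoformate in ethanol with pyridinium p-toluenesulfonate then gives 7.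

**Step 11.** Triflyl transfer from the electron-poor triflate to the phenoxide (attack at sulfur) and slow reductive elimination at the doubly ortho-substituted aryl palladium centre may both divert the coupling; the benzylic acetate may also be activated by palladium.
Fallback from 13 and 7 back to 17, by nucleophilic aromatic substitution: deoxyfluorination of phenol 13 (PhenoFluor, CsF, PhMe, 110 °C) gives aryl fluoride F10, activated by the ortho formyl and ortho ester groups. Phenol 7 displaces fluoride (K3PO4, MeCN, 50 °C) to give formyl diaryl ether F11. Since the ring B aldehyde is an acetal, NaBH4 reduces only the ring A formyl group to alcohol F12, and acetylation (Ac2O, pyridine) gives 17.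

**Step 15.** The bulky tricyclic lactol may be a poor substrate for the enzyme, the enzyme may prefer the wrong enantiomer, or racemisation may be too slow to keep up with acylation.
Fallback from 23 to 24, without an enzyme: acylative dynamic kinetic resolution with acetic anhydride (1.1 equiv), iPr2NEt and a chiral nucleophilic acyl-transfer catalyst of the benzotetramisole or chiral 4-aminopyridine type at low temperature. Both antipodes of such catalysts are available, so the (R)-acetate can be addressed; no new compound is made.

**Step 16.** The released lactol may epimerise through the ring-opened form before it is isolated, and cleavage of the hindered benzylic acetate may lag behind.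
Fallback from 23 to 25, by physical resolution: lipase-catalysed alcoholysis (Novozym 435, n-BuOH, t-BuOMe) removes the a6 acetate from racemic 23 to give racemic lactol F13. Its enantiomers are separated by chromatography on a chiral stationary phase with an acidic, base-free eluent at low temperature, and 25 is collected and crystallised directly.

## Further compounds

F1 | step 13 | 2-(trimethylsilyl)ethyl 3-(acetoxymethyl)-2-[2-formyl-4-hydroxy-3-(methoxycarbonyl)-5-methylphenoxy]-4-methoxy-6-methylbenzoate | COc1cc(C)c(C(=O)OCC[Si](C)(C)C)c(Oc2cc(C)c(O)c(C(=O)OC)c2C=O)c1COC(C)=O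
F2 | step 13 | para-quinol acetate: 2-(trimethylsilyl)ethyl 3-(acetoxymethyl)-2-[1-acetoxy-2-formyl-3-(methoxycarbonyl)-5-methyl-4-oxocyclohexa-2,5-dien-1-yl]oxy-4-methoxy-6-methylbenzoate, racemic | COc1cc(C)c(C(=O)OCC[Si](C)(C)C)c(OC2(OC(C)=O)C=C(C)C(=O)C(C(=O)OC)=C2C=O)c1COC(C)=O
F3 | step 13 | 2-(trimethylsilyl)ethyl 2-[6-acetoxy-2-formyl-4-hydroxy-3-(methoxycarbonyl)-5-methylphenoxy]-3-(acetoxymethyl)-4-methoxy-6-methylbenzoate | COc1cc(C)c(C(=O)OCC[Si](C)(C)C)c(Oc2c(OC(C)=O)c(C)c(O)c(C(=O)OC)c2C=O)c1COC(C)=O
F4 | step 13 | 3-(acetoxymethyl)-2-[2-formyl-4,6-dihydroxy-3-(methoxycarbonyl)-5-methylphenoxy]-4-methoxy-6-methylbenzoic acid | COc1cc(C)c(C(=O)O)c(Oc2c(O)c(C)c(O)c(C(=O)OC)c2C=O)c1COC(C)=O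
F5 | step 3 | methyl 4-oxobut-2-ynoate | COC(=O)C#CC=O
F6 | step 3 | 2-(triethylsilyloxy)-4-methylfuran | Cc1coc(O[Si](CC)(CC)CC)c1
F7 | step 3 | methyl 6-formyl-2-hydroxy-3-methyl-5-(triethylsilyloxy)benzoate | COC(=O)c1c(O)c(C)cc(O[Si](CC)(CC)CC)c1C=O
F8 | step 3 | methyl 2-(tert-butyldimethylsilyloxy)-6-formyl-3-methyl-5-(triethylsilyloxy)benzoate | COC(=O)c1c(O[Si](C)(C)C(C)(C)C)c(C)cc(O[Si](CC)(CC)CC)c1C=O
F9 | step 3 | methyl 2-(tert-butyldimethylsilyloxy)-6-formyl-5-hydroxy-3-methylbenzoate | COC(=O)c1c(O[Si](C)(C)C(C)(C)C)c(C)cc(O)c1C=O
F10 | step 11 | 2-(trimethylsilyl)ethyl 2-fluoro-3-formyl-4-methoxy-6-methylbenzoate | Cc1cc(OC)c(C=O)c(F)c1C(=O)OCC[Si](C)(C)C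
F11 | step 11 | 2-(trimethylsilyl)ethyl 2-[4-(tert-butyldimethylsilyloxy)-2-(diethoxymethyl)-3-(methoxycarbonyl)-5-methylphenoxy]-3-formyl-4-methoxy-6-methylbenzoate | COc1cc(C)c(C(=O)OCC[Si](C)(C)C)c(Oc2cc(C)c(O[Si](C)(C)C(C)(C)C)c(C(=O)OC)c2C(OCC)OCC)c1C=O
F12 | step 11 | 2-(trimethylsilyl)ethyl 2-[4-(tert-butyldimethylsilyloxy)-2-(diethoxymethyl)-3-(methoxycarbonyl)-5-methylphenoxy]-3-(hydroxymethyl)-4-methoxy-6-methylbenzoate | COc1cc(C)c(C(=O)OCC[Si](C)(C)C)c(Oc2cc(C)c(O[Si](C)(C)C(C)(C)C)c(C(=O)OC)c2C(OCC)OCC)c1CO
F0 | step 15 | none | none
F13 | step 16 | racemic hydroxyphthalide depsidone with a6 CH2OH (racemate of 25) | COc1cc(C)c2c(c1CO)Oc1c(c(C)c(O)c3c1C(O)OC3=O)OC2=O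
A1 | alternative 1 | 5-(benzyloxy)-2-bromo-4-(methoxycarbonyl)-6-methylphenyl 3-(benzyloxymethyl)-2-hydroxy-4-methoxy-6-methylbenzoate | COc1cc(C)c(C(=O)Oc2c(Br)cc(C(=O)OC)c(OCc3ccccc3)c2C)c(O)c1COCc1ccccc1
A2 | alternative 1 | 1,3-bis(trimethylsilyl) dienol ether of 5-(benzyloxy)-2-bromo-4-(methoxycarbonyl)-6-methylphenyl 5-(benzyloxy)-3-oxopentanoate | C[Si](C)(C)OC(Oc1c(Br)cc(C(=O)OC)c(OCc2ccccc2)c1C)=CC(O[Si](C)(C)C)=CCOCc1ccccc1
A3 | alternative 1 | 4,4-dimethoxybut-3-en-2-one | CC(=O)C=C(OC)OC
A4 | alternative 2 | protected depsidone with a6 CH2OSi(t-Bu)Me2, b4 OBn, b5 CO2Me and b6 CH(OMe)2 | COc1cc(C)c2c(c1CO[Si](C)(C)C(C)(C)C)Oc1c(c(C)c(OCc3ccccc3)c(C(=O)OC)c1C(OC)OC)OC2=O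
A5 | alternative 2 | methyl 2-(benzyloxy)-4-(but-2-ynoyloxy)-6-(dimethoxymethyl)-3-methyl-5-{[2-(tert-butyldimethylsilyloxymethyl)-3-methoxybuta-1,3-dien-1-yl]oxy}benzoate | COC(=C)C(CO[Si](C)(C)C(C)(C)C)=COc1c(OC(=O)C#CC)c(C)c(OCc2ccccc2)c(C(=O)OC)c1C(OC)OC
A6 | alternative 3 | depsidone-fused 3-methylisocoumarin with a6 CH2OSi(t-Bu)Me2 and b4 OCH2OMe | COc1cc(C)c2c(c1CO[Si](C)(C)C(C)(C)C)Oc1c(c(C)c(OCOC)c3c1C=C(C)OC3=O)OC2=O
A7 | alternative 3 | depsidone b5 carboxylic acid with hydrogen on b6, a6 CH2OSi(t-Bu)Me2 and b4 OCH2OMe | COc1cc(C)c2c(c1CO[Si](C)(C)C(C)(C)C)Oc1cc(C(=O)O)c(OCOC)c(C)c1OC2=O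
A8 | alternative 3 | isopropenyl acetate | CC(=C)OC(C)=O
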